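**Retrosynthetic overview**

- Feature: the only stereocentre, chain carbon C3, is bonded to ring A at C3', next to the C2' phenol oxygen. It carries two two-carbon arms, C1=C2 and C4–C5, which can both be vinyl groups; a vinyl group on O2' reaches one of them and closes a six-membered 4H-chromene ring (O2', C1, C2, C3, C3', C2').
- Disconnections, backwards: chalcone C=C (aldol condensation at the ring A acetyl group); C1–aryl bond and C1=C2 (aryl addition to a C1 aldehyde, then dehydration); C5–C6 (hydroboration of the surviving vinyl group, alkyl–alkyl Suzuki coupling); chromene C1=C2 (ring-closing metathesis that selects one of two enantiotopic vinyl groups).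
- The triene comes from 2',4'-dihydroxy-6'-methoxyacetophenone by O4'-pentadienylation, aromatic Claisen shift to C3', O4'-silylation and O2'-vinylation.
- Rings: ring A and the three 4-oxyphenyl rings are bought; the 4H-chromene ring is the only ring made (step 6) and is opened again by hydrolysis (step 9).
- Phenols travel as silyl ethers, and O2' as an allyl ether once the ring is opened, so the end needs only zerovalent palladium and buffered fluoride; acid is avoided because it would close O2' or O4' onto the styrene.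

Key step: step 6

Assumption: chain carbons C1–C7 are counted from the styrenyl end, and primed numbers refer to ring A with C1' bearing the acyl group.
Assumption: the sense of induction of the biphenolate ligand cannot be predicted safely for this triene; the route is written for whichever antipode delivers (4R)-8, both antipodes being accessible.
Assumption: hydroxy aldehyde 13 is drawn open-chain; it should equilibrate with its cyclic hemiacetal (a 2-chromanol), and under K2CO3 both forms should react as the phenoxide aldehyde.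

**Route**

Step 1
Reactants: 1 penta-1,4-dien-3-ol
Product: 2 (E)-5-bromopenta-1,3-diene
Conditions: 48% aq HBr, 0 °C to rt; used crude, kept cold and dark
Reagents that add atoms: hydrogen bromide, Br
Why: Allylic transposition through the pentadienyl cation (SN1-type substitution), in which bromide adds at a chain terminus and the conjugated primary E bromide should form as the thermodynamic product.

Step 2
Reactants: 3 2',4'-dihydroxy-6'-methoxyacetophenone; 2 (E)-5-bromopenta-1,3-diene
Product: 4 1-[2-hydroxy-6-methoxy-4-[(2E)-penta-2,4-dien-1-yloxy]phenyl]ethan-1-one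
Conditions: K2CO3, acetone, rt to 40 °C
Reagents that add atoms: none
Why: Williamson etherification that should take place only at the 4-hydroxyl, which is para to the acetyl group and not hydrogen-bonded, while the 2-hydroxyl stays locked in the chelate with the carbonyl oxygen; attack at either end of the pentadienyl system gives the same linear ether.

Step 3
Reactants: 4 pentadienyl ether
Product: 5 1-[2,4-dihydroxy-6-methoxy-3-(penta-1,4-dien-3-yl)phenyl]ethan-1-one
Conditions: PhNEt2, 185 °C, 0.05 M, Ar
Reagents that add atoms: none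
Why: Aromatic Claisen rearrangement, in which the [3,3] shift joins C3 of the dienyl chain to an ortho carbon and tautomerisation leaves the divinylmethyl group; the ether is placed on O4' so that the para carbon is the acetyl-bearing C1' and the [5,5] shift open to pentadienyl aryl ethers has no productive outlet, and the hydrogen-bonded 2-hydroxyl/acetyl chelate should direct migration to C3' rather than C5' by bond fixation.

Step 4
Reactants: 5 divinylmethyl resorcinol ketone
Product: 6 1-[2-hydroxy-6-methoxy-3-(penta-1,4-dien-3-yl)-4-(triisopropylsilyloxy)phenyl]ethan-1-one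
Conditions: TIPSCl, imidazole, DMF, rt to 40 °C
Reagents that add atoms: triisopropylsilyl chloride, CC(C)[Si](Cl)(C(C)C)C(C)C
Why: Silyl ether formation at the free 4-hydroxyl, since the chelated 2-hydroxyl between two ortho substituents should not react with the bulky chloride; the triisopropylsilyl ether is chosen because it should survive the later phosphate, carbonate and dilute acid and leave with fluoride at the end.

Step 5
Reactants: 6 silyl-protected phenol
Product: 7 1-[2-(ethenyloxy)-6-methoxy-3-(penta-1,4-dien-3-yl)-4-(triisopropylsilyloxy)phenyl]ethan-1-one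
Conditions: Cu(OAc)2, 2,4,6-trivinylcyclotriboroxane–pyridine complex, pyridine, CH2Cl2, air, rt
Reagents that add atoms: 2,4,6-trivinylcyclotriboroxane–pyridine complex, C=CB1OB(C=C)OB(C=C)O1.c1ccncc1
Why: Chan–Lam oxidative O-vinylation, in which the copper phenoxide takes a vinyl group from boron and the C–O bond forms by reductive elimination at room temperature under near-neutral conditions that should leave the skipped diene and the methyl ketone alone.

Step 6
Reactants: 7 divinylmethyl aryl vinyl ether
Product: 8 1-[(4R)-4-ethenyl-7-methoxy-5-(triisopropylsilyloxy)-4H-chromen-8-yl]ethan-1-one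
Conditions: Mo(=N-2,6-iPr2C6H3)(=CHCMe2Ph)[3,3'-di-tert-butyl-5,5',6,6'-tetramethylbiphenyl-2,2'-diolate] (10 mol %) of the enantiomeric series that gives (4R)-8, C6H6 (0.02 M), 22 to 50 °C, N2, ethylene vented
Reagents that add atoms: none
Why: The molybdenum alkylidene exchanges reversibly onto the terminal all-carbon vinyl groups (loading on the vinyl ether would give a sluggish oxygen-substituted alkylidene), adds [2+2] to the tethered O-vinyl group and cycloreverts to the chromene and Mo=CH2, which re-enters the cycle with loss of ethylene. The closest known reaction type is molybdenum-catalysed asymmetric ring-closing metathesis of enol ether trienes to six-membered cyclic enol ethers. The one ring formed (O1, C2, C3, C4, C4a, C8a) closes as a six-membered ring by ring-closing olefin metathesis with the new C2=C3 bond inside the ring. The C4 stereocentre arises by selection between the two enantiotopic vinyl groups under catalyst control: in the pocket of the chiral biphenolate only one of the two diastereomeric alkylidene–olefin arrangements should reach the metallacyclobutane, and alkylidene exchange between the vinyl groups keeps the unproductive one from being a dead end. The step needs enantiotopos selectivity, ring-size selectivity and chemoselectivity: the short aryl ether tether allows only the six-membered closure (closure between the two vinyl groups would be a cyclopropene), and the acetyl group, the one function an alkylidene could olefinate, is twisted out of the ring plane between two ortho substituents and lies meta to the carbene-bearing arm, out of its intramolecular reach.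

Step 7
Reactants: 9 4-(2-bromoethyl)phenol
Product: 10 [4-(2-bromoethyl)phenoxy]triisopropylsilane
Conditions: TIPSCl, imidazole, CH2Cl2, rt
Reagents that add atoms: triisopropylsilyl chloride, CC(C)[Si](Cl)(C(C)C)C(C)C
Why: Phenol silylation under imidazole catalysis, mild enough to leave the primary bromide in place, giving an aryl silyl ether that should withstand the basic coupling and the acidic hydrolysis that follow.

Step 8
Reactants: 8 vinyl chromene; 10 silyl-protected bromide
Product: 12 1-[(4R)-7-methoxy-5-(triisopropylsilyloxy)-4-[4-[4-(triisopropylsilyloxy)phenyl]butyl]-4H-chromen-8-yl]ethan-1-one, via alkylborane 11 (not isolated)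
Conditions: 9-BBN, THF, 0 °C to rt; then 10, Pd(OAc)2 (4 mol %), PCy3 (8 mol %), K3PO4·H2O, THF, rt
Reagents that add atoms: none
Why: Anti-Markovnikov hydroboration of the monosubstituted vinyl group, which should be much faster than attack on the cyclic enol ether or the hindered ketone, followed by alkyl–alkyl Suzuki–Miyaura coupling with the primary bromide, where the bulky electron-rich phosphine lets oxidative addition and transmetalation outrun β-hydride elimination; the stereocentre is not touched.

Step 9
Reactants: 12 butyl chromene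
Product: 13 (3R)-3-[3-acetyl-2-hydroxy-4-methoxy-6-(triisopropylsilyloxy)phenyl]-7-[4-(triisopropylsilyloxy)phenyl]heptanal
Conditions: 1 M aq HCl, THF, 40 °C
Reagents that add atoms: water, O
Why: Acid-catalysed enol ether hydrolysis (protonation at C3 of the chromene, addition of water to the oxocarbenium ion at C2) opens the ring to the C1 aldehyde and the free 2'-phenol under conditions the aryl triisopropylsilyl ethers should tolerate; C3 is not enolisable and keeps its configuration.

Step 10
Reactants: 13 hydroxy aldehyde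
Product: 14 (3R)-3-[3-acetyl-4-methoxy-2-(prop-2-en-1-yloxy)-6-(triisopropylsilyloxy)phenyl]-7-[4-(triisopropylsilyloxy)phenyl]heptanal
Conditions: allyl bromide, K2CO3, acetone, rt to 40 °C
Reagents that add atoms: allyl bromide, C=CCBr
Why: Williamson O-allylation of the ortho-acyl phenoxide, the dominant anion in the ring–chain equilibrium, which fixes the open aldehyde and masks O2' so that it cannot close onto C1 during the arylation and dehydration.

Step 11
Reactants: 15 4-iodophenol
Product: 16 tert-butyl(4-iodophenoxy)dimethylsilane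
Conditions: TBSCl, imidazole, CH2Cl2, rt
Reagents that add atoms: tert-butyldimethylsilyl chloride, CC(C)(C)[Si](C)(C)Cl
Why: Standard phenol silylation; the tert-butyldimethylsilyl ether is sufficient here because no aqueous acid or base follows its introduction.

Step 12
Reactants: 14 allyl-protected aldehyde; 16 silyl-protected aryl iodide
Product: 18 1-[3-[(1RS,3R)-1-[4-(tert-butyldimethylsilyloxy)phenyl]-1-hydroxy-7-[4-(triisopropylsilyloxy)phenyl]heptan-3-yl]-6-methoxy-2-(prop-2-en-1-yloxy)-4-(triisopropylsilyloxy)phenyl]ethan-1-one, via arylchromium 17 (not isolated)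
Conditions: CrCl2, NiCl2 (2 mol %), DMF, rt
Reagents that add atoms: none
Why: Nozaki–Hiyama–Kishi arylation, in which zerovalent nickel inserts into the aryl iodide, the aryl group passes to trivalent chromium and adds to the aldehyde but not to the hindered methyl ketone; the new carbinol centre at C1 is not controlled and need not be, since C1 becomes sp2 in the next step.

Step 13
Reactants: 18 benzylic alcohol
Product: 20 1-[3-[(1E,3R)-1-[4-(tert-butyldimethylsilyloxy)phenyl]-7-[4-(triisopropylsilyloxy)phenyl]hept-1-en-3-yl]-6-methoxy-2-(prop-2-en-1-yloxy)-4-(triisopropylsilyloxy)phenyl]ethan-1-one, via sulfamate ester 19 (not isolated)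
Conditions: methyl N-(triethylammoniosulfonyl)carbamate (Burgess reagent), PhMe, rt to 60 °C
Reagents that add atoms: none
Why: Burgess dehydration, a syn-elimination through the sulfamate ester under neutral conditions, for which C2 offers the only β-hydrogens, so the conjugated E styrene should form without an acid that would let a flanking oxygen capture C1; C3 is untouched.

Step 14
Reactants: 20 styrene ketone; 21 4-(tert-butyldimethylsilyloxy)benzaldehyde
Product: 24 (2E)-3-[4-(tert-butyldimethylsilyloxy)phenyl]-1-[3-[(1E,3R)-1-[4-(tert-butyldimethylsilyloxy)phenyl]-7-[4-(triisopropylsilyloxy)phenyl]hept-1-en-3-yl]-6-methoxy-2-(prop-2-en-1-yloxy)-4-(triisopropylsilyloxy)phenyl]prop-2-en-1-one, via aldol adduct 22 (not isolated), via mesylate 23 (not isolated)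
Conditions: LiN(SiMe3)2 (1.05 equiv), THF, −78 °C; 21, −78 °C; then MsCl, Et3N, −78 °C to rt
Reagents that add atoms: none
Why: Directed aldol addition of the lithium enolate of the methyl ketone followed by mesylation and E1cB elimination, an aldol condensation to the E chalcone without hydroxide so that the aryl silyl ethers survive; the slight excess of amide at −78 °C should enolise only the ketone and leave the doubly activated C3–H alone.

Step 15
Reactants: 24 allyl-protected chalcone
Product: 25 (2E)-3-[4-(tert-butyldimethylsilyloxy)phenyl]-1-[3-[(1E,3R)-1-[4-(tert-butyldimethylsilyloxy)phenyl]-7-[4-(triisopropylsilyloxy)phenyl]hept-1-en-3-yl]-2-hydroxy-6-methoxy-4-(triisopropylsilyloxy)phenyl]prop-2-en-1-one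
Conditions: Pd(PPh3)4 (5 mol %), PhNHMe, THF, rt
Reagents that add atoms: none
Why: Palladium-catalysed deallylation (Tsuji–Trost type), in which zerovalent palladium ionises the allyl ether of the ortho-acyl phenol, a good leaving group, and N-methylaniline traps the allyl fragment without adding to the enone.

Step 16
Reactants: 25 silyl-protected chalcone
Product: 26 (2E)-1-[3-[(1E,3R)-1,7-bis(4-hydroxyphenyl)hept-1-en-3-yl]-2,4-dihydroxy-6-methoxyphenyl]-3-(4-hydroxyphenyl)prop-2-en-1-one
Conditions: Bu4NF, AcOH (1:1), THF, 0 °C to rt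
Reagents that add atoms: none
Why: Fluoride-induced cleavage of the four aryl silyl ethers, buffered with acetic acid so that the 2'-hydroxychalcone should not cyclise to the flavanone and no acid strong enough to protonate the styrene is present.

**Compound list**

1 | penta-1,4-dien-3-ol | C=CC(O)C=C | starting material
2 | (E)-5-bromopenta-1,3-diene | C=C/C=C/CBr | intermediate
3 | 2',4'-dihydroxy-6'-methoxyacetophenone | CC(=O)c1c(O)cc(O)cc1OC | starting material
4 | 1-[2-hydroxy-6-methoxy-4-[(2E)-penta-2,4-dien-1-yloxy]phenyl]ethan-1-one | CC(=O)c1c(O)cc(OC/C=C/C=C)cc1OC | intermediate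
5 | 1-[2,4-dihydroxy-6-methoxy-3-(penta-1,4-dien-3-yl)phenyl]ethan-1-one | CC(=O)c1c(O)c(C(C=C)C=C)c(O)cc1OC | intermediate
6 | 1-[2-hydroxy-6-methoxy-3-(penta-1,4-dien-3-yl)-4-(triisopropylsilyloxy)phenyl]ethan-1-one | CC(=O)c1c(O)c(C(C=C)C=C)c(O[Si](C(C)C)(C(C)C)C(C)C)cc1OC | intermediate
7 | 1-[2-(ethenyloxy)-6-methoxy-3-(penta-1,4-dien-3-yl)-4-(triisopropylsilyloxy)phenyl]ethan-1-one (key-step precursor) | CC(=O)c1c(OC=C)c(C(C=C)C=C)c(O[Si](C(C)C)(C(C)C)C(C)C)cc1OC | intermediate
8 | 1-[(4R)-4-ethenyl-7-methoxy-5-(triisopropylsilyloxy)-4H-chromen-8-yl]ethan-1-one (key-step product) | COc1cc(O[Si](C(C)C)(C(C)C)C(C)C)c2c(OC=C[C@H]2C=C)c1C(C)=O | intermediate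
9 | 4-(2-bromoethyl)phenol | Oc1ccc(CCBr)cc1 | starting material
10 | [4-(2-bromoethyl)phenoxy]triisopropylsilane | CC(C)[Si](Oc1ccc(CCBr)cc1)(C(C)C)C(C)C | intermediate
11 | 1-[(4R)-4-[2-(9-borabicyclo[3.3.1]nonan-9-yl)ethyl]-7-methoxy-5-(triisopropylsilyloxy)-4H-chromen-8-yl]ethan-1-one (alkylborane; not isolated) | COc1cc(O[Si](C(C)C)(C(C)C)C(C)C)c2c(OC=C[C@H]2CCB2C3CCCC2CCC3)c1C(C)=O | intermediate
12 | 1-[(4R)-7-methoxy-5-(triisopropylsilyloxy)-4-[4-[4-(triisopropylsilyloxy)phenyl]butyl]-4H-chromen-8-yl]ethan-1-one | COc1cc(O[Si](C(C)C)(C(C)C)C(C)C)c2c(OC=C[C@H]2CCCCc3ccc(O[Si](C(C)C)(C(C)C)C(C)C)cc3)c1C(C)=O | intermediate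
13 | (3R)-3-[3-acetyl-2-hydroxy-4-methoxy-6-(triisopropylsilyloxy)phenyl]-7-[4-(triisopropylsilyloxy)phenyl]heptanal (open form of the 2-chromanol hemiacetal) | COc1cc(O[Si](C(C)C)(C(C)C)C(C)C)c([C@@H](CC=O)CCCCc2ccc(O[Si](C(C)C)(C(C)C)C(C)C)cc2)c(O)c1C(C)=O | intermediate
14 | (3R)-3-[3-acetyl-4-methoxy-2-(prop-2-en-1-yloxy)-6-(triisopropylsilyloxy)phenyl]-7-[4-(triisopropylsilyloxy)phenyl]heptanal | COc1cc(O[Si](C(C)C)(C(C)C)C(C)C)c([C@@H](CC=O)CCCCc2ccc(O[Si](C(C)C)(C(C)C)C(C)C)cc2)c(OCC=C)c1C(C)=O | intermediate
15 | 4-iodophenol | Oc1ccc(I)cc1 | starting material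
16 | tert-butyl(4-iodophenoxy)dimethylsilane | CC(C)(C)[Si](C)(C)Oc1ccc(I)cc1 | intermediate
17 | [4-(tert-butyldimethylsilyloxy)phenyl]chromium dichloride (arylchromium; not isolated) | CC(C)(C)[Si](C)(C)Oc1ccc([Cr](Cl)Cl)cc1 | intermediate
18 | 1-[3-[(1RS,3R)-1-[4-(tert-butyldimethylsilyloxy)phenyl]-1-hydroxy-7-[4-(triisopropylsilyloxy)phenyl]heptan-3-yl]-6-methoxy-2-(prop-2-en-1-yloxy)-4-(triisopropylsilyloxy)phenyl]ethan-1-one | COc1cc(O[Si](C(C)C)(C(C)C)C(C)C)c([C@@H](CC(O)c2ccc(O[Si](C)(C)C(C)(C)C)cc2)CCCCc2ccc(O[Si](C(C)C)(C(C)C)C(C)C)cc2)c(OCC=C)c1C(C)=O | intermediate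
19 | N-(methoxycarbonyl)sulfamate ester of alcohol 18 at C1 (not isolated) | COc1cc(O[Si](C(C)C)(C(C)C)C(C)C)c([C@@H](CC(OS(=O)(=O)NC(=O)OC)c2ccc(O[Si](C)(C)C(C)(C)C)cc2)CCCCc2ccc(O[Si](C(C)C)(C(C)C)C(C)C)cc2)c(OCC=C)c1C(C)=O | intermediate
20 | 1-[3-[(1E,3R)-1-[4-(tert-butyldimethylsilyloxy)phenyl]-7-[4-(triisopropylsilyloxy)phenyl]hept-1-en-3-yl]-6-methoxy-2-(prop-2-en-1-yloxy)-4-(triisopropylsilyloxy)phenyl]ethan-1-one | COc1cc(O[Si](C(C)C)(C(C)C)C(C)C)c([C@@H](/C=C/c2ccc(O[Si](C)(C)C(C)(C)C)cc2)CCCCc2ccc(O[Si](C(C)C)(C(C)C)C(C)C)cc2)c(OCC=C)c1C(C)=O | intermediate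
21 | 4-(tert-butyldimethylsilyloxy)benzaldehyde | CC(C)(C)[Si](C)(C)Oc1ccc(C=O)cc1 | starting material
22 | β-hydroxy ketone from 20 and 21 (aldol adduct, both carbinol epimers; not isolated) | COc1cc(O[Si](C(C)C)(C(C)C)C(C)C)c([C@@H](/C=C/c2ccc(O[Si](C)(C)C(C)(C)C)cc2)CCCCc2ccc(O[Si](C(C)C)(C(C)C)C(C)C)cc2)c(OCC=C)c1C(=O)CC(O)c1ccc(O[Si](C)(C)C(C)(C)C)cc1 | intermediate
23 | methanesulfonate of aldol adduct 22 (not isolated) | COc1cc(O[Si](C(C)C)(C(C)C)C(C)C)c([C@@H](/C=C/c2ccc(O[Si](C)(C)C(C)(C)C)cc2)CCCCc2ccc(O[Si](C(C)C)(C(C)C)C(C)C)cc2)c(OCC=C)c1C(=O)CC(OS(C)(=O)=O)c1ccc(O[Si](C)(C)C(C)(C)C)cc1 | intermediate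
24 | (2E)-3-[4-(tert-butyldimethylsilyloxy)phenyl]-1-[3-[(1E,3R)-1-[4-(tert-butyldimethylsilyloxy)phenyl]-7-[4-(triisopropylsilyloxy)phenyl]hept-1-en-3-yl]-6-methoxy-2-(prop-2-en-1-yloxy)-4-(triisopropylsilyloxy)phenyl]prop-2-en-1-one | COc1cc(O[Si](C(C)C)(C(C)C)C(C)C)c([C@@H](/C=C/c2ccc(O[Si](C)(C)C(C)(C)C)cc2)CCCCc2ccc(O[Si](C(C)C)(C(C)C)C(C)C)cc2)c(OCC=C)c1C(=O)/C=C/c1ccc(O[Si](C)(C)C(C)(C)C)cc1 | intermediate
25 | (2E)-3-[4-(tert-butyldimethylsilyloxy)phenyl]-1-[3-[(1E,3R)-1-[4-(tert-butyldimethylsilyloxy)phenyl]-7-[4-(triisopropylsilyloxy)phenyl]hept-1-en-3-yl]-2-hydroxy-6-methoxy-4-(triisopropylsilyloxy)phenyl]prop-2-en-1-one | COc1cc(O[Si](C(C)C)(C(C)C)C(C)C)c([C@@H](/C=C/c2ccc(O[Si](C)(C)C(C)(C)C)cc2)CCCCc2ccc(O[Si](C(C)C)(C(C)C)C(C)C)cc2)c(O)c1C(=O)/C=C/c1ccc(O[Si](C)(C)C(C)(C)C)cc1 | intermediate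
26 | (2E)-1-[3-[(1E,3R)-1,7-bis(4-hydroxyphenyl)hept-1-en-3-yl]-2,4-dihydroxy-6-methoxyphenyl]-3-(4-hydroxyphenyl)prop-2-en-1-one | COc1cc(O)c([C@@H](/C=C/c2ccc(O)cc2)CCCCc2ccc(O)cc2)c(O)c1C(=O)/C=C/c1ccc(O)cc1 | target

**Step count**

Total step count: 16. Longest linear sequence: 14 steps (steps 1–6, 8–10 and 12–16).

**Steps most likely to fail**

Step 6. The alkylidene may be consumed by Wittig-type olefination of the acetyl carbonyl, or the two enantiotopic vinyl groups may not be told apart well enough. Fallback, setting out from triene 7: ring closure without asymmetric induction by RuCl2(H2IMes)(=CH-2-iPrOC6H4), the second-generation Hoveyda–Grubbs catalyst, in toluene at 60–80 °C. Ruthenium alkylidenes tolerate ketones, and closure of aryl vinyl ethers onto allylic olefins to 4H-chromenes is known with such catalysts. This should give racemic 1-[4-ethenyl-7-methoxy-5-(triisopropylsilyloxy)-4H-chromen-8-yl]ethan-1-one F1. Preparative HPLC on a polysaccharide carbamate chiral stationary phase would then separate chromene 8 from 1-[(4S)-4-ethenyl-7-methoxy-5-(triisopropylsilyloxy)-4H-chromen-8-yl]ethan-1-one F2, and the route is rejoined at 8.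

Step 5. Ligand exchange of the hindered, hydrogen-bonded phenol at copper may be so slow that protodeboronation and homocoupling of the vinyl donor win. Fallback, setting out from phenol 6: the vinyl group would be built in two operations by known chemistry. Mitsunobu etherification with 2-(phenylselanyl)ethanol (PPh3, DIAD, THF) should give 1-[6-methoxy-3-(penta-1,4-dien-3-yl)-2-[2-(phenylselanyl)ethoxy]-4-(triisopropylsilyloxy)phenyl]ethan-1-one F3. Oxidation with NaIO4 (NaHCO3, MeOH–THF–H2O, 0 °C) should give the selenoxide 1-[2-[2-(benzeneseleninyl)ethoxy]-6-methoxy-3-(penta-1,4-dien-3-yl)-4-(triisopropylsilyloxy)phenyl]ethan-1-one F4. Warming F4 in toluene with iPr2NH, which traps the selenenic acid, should bring about syn-elimination toward the only β-hydrogens and return vinyl ether 7.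

Step 3. The dienyl group may migrate to the other ortho carbon, C5', or the dienyl ether may polymerise at the temperature of the rearrangement. Fallback, setting out from acetophenone 3 and bromide 2: the dienyl group would be delivered from O2', whose only free ortho carbon is C3'. Silylation of the 4-hydroxyl of 3 (TIPSCl, imidazole, DMF) should give 1-[2-hydroxy-6-methoxy-4-(triisopropylsilyloxy)phenyl]ethan-1-one F5. Alkylation of the chelated 2-hydroxyl with 2 (K2CO3, acetone, reflux) should give 1-[2-methoxy-6-[(2E)-penta-2,4-dien-1-yloxy]-4-(triisopropylsilyloxy)phenyl]ethan-1-one F6. Heating F6 in PhNEt2 at 185 °C should give phenol 6 directly, so step 4 falls away. The price is competition from the [5,5] shift to the free para carbon C5', whose linear dienyl product is a constitutional isomer that should be separable.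

**Further compounds**

F1 | step 6 | racemic 1-[4-ethenyl-7-methoxy-5-(triisopropylsilyloxy)-4H-chromen-8-yl]ethan-1-one | COc1cc(O[Si](C(C)C)(C(C)C)C(C)C)c2c(OC=CC2C=C)c1C(C)=O
F2 | step 6 | 1-[(4S)-4-ethenyl-7-methoxy-5-(triisopropylsilyloxy)-4H-chromen-8-yl]ethan-1-one | COc1cc(O[Si](C(C)C)(C(C)C)C(C)C)c2c(OC=C[C@@H]2C=C)c1C(C)=O
F3 | step 5 | 1-[6-methoxy-3-(penta-1,4-dien-3-yl)-2-[2-(phenylselanyl)ethoxy]-4-(triisopropylsilyloxy)phenyl]ethan-1-one | CC(=O)c1c(OCC[Se]c2ccccc2)c(C(C=C)C=C)c(O[Si](C(C)C)(C(C)C)C(C)C)cc1OC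
F4 | step 5 | 1-[2-[2-(benzeneseleninyl)ethoxy]-6-methoxy-3-(penta-1,4-dien-3-yl)-4-(triisopropylsilyloxy)phenyl]ethan-1-one | CC(=O)c1c(OCC[Se](=O)c2ccccc2)c(C(C=C)C=C)c(O[Si](C(C)C)(C(C)C)C(C)C)cc1OC
F5 | step 3 | 1-[2-hydroxy-6-methoxy-4-(triisopropylsilyloxy)phenyl]ethan-1-one | CC(=O)c1c(O)cc(O[Si](C(C)C)(C(C)C)C(C)C)cc1OC
F6 | step 3 | 1-[2-methoxy-6-[(2E)-penta-2,4-dien-1-yloxy]-4-(triisopropylsilyloxy)phenyl]ethan-1-one | CC(=O)c1c(OC/C=C/C=C)cc(O[Si](C(C)C)(C(C)C)C(C)C)cc1OC
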